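The data are simulated for an exercise; the scatter is artificial.

**The question.** I wanted to know whether a racemic charge stirred with the single-handed reagent holds a higher excess of left-handed product at 40 min or at 80 min. East and south-east are one recipe read at two times.

| flask | left-handed substrate | right-handed substrate | reagent | remark | time |
|---|---|---|---|---|---|
| dawn | 0.20 M | 0.20 M | 1.3 equiv | run made earlier |  |
| autumn | 0.20 M | 0.20 M | 3 equiv | run made earlier |  |
| east | 0.20 M | 0.20 M | 2.00 equiv |  | 40 min |
| south-east | 0.20 M | 0.20 M | 2.00 equiv |  | 80 min |

- dawn (time / min: left-handed product / %, right-handed product / %, left-handed substrate / %): 3.00: 7.7, 0.7, 41.2; 6.00: 12.6, 1.7, 35.7; 12.0: 18.4, 1.6, 28.8; 20.0: 22.9, 4.2, 23.0; 40.0: 28.3, 7.3, 17.5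
- autumn (time / min: left-handed product / %, right-handed product / %, left-handed substrate / %): 4.00: 18.9, 0.5, 29.5; 10.0: 30.5, 2.6, 16.5; 20.0: 38.3, 6.4, 7.9; 30.0: 40.5, 9.3, 5.7; 40.0: 40.2, 12.1, 3.6

(readings scatter by 0.5 percentage points)

- reagent is single-handed; left-handed substrate and right-handed substrate are mirror images of each other, charged as a racemate, each of them at the stated concentration
- an excess is below zero if the other one leads
- the handed part of reagent does not stay in what it makes, so the products of the two hands are mirror images too

* the flask that ends with the higher excess of left-handed product over right-handed product in the product, or "neither" when 2 percentage points or less lies between them (east / south-east / neither)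
* excess of left-handed product over right-handed product in the product at the end, east
* excess of left-handed product over right-handed product in the product at the end, south-east

**Turned round.** For neither to lead, the excess in the product would have to move by no more than 2 percentage points between those times, and for south-east to lead it would have to rise by more than that. So I read its fall. In the dawn run it went from 69.0% at 20.0 min to 59.0% at 40.0 min. In the autumn run it went from 71.4% at 20.0 min to 53.7% at 40.0 min.

**My reckoning.** Since 2.00 equiv lies between 1.3 equiv and 3 equiv, I averaged the two falls. That gave 0.0110 min⁻¹, the erosion constant: the fraction of the excess lost per minute (a first-order loss constant), as a reading. Averaging the later readings likewise put east at 56.3%. A tie allows a constant of 9.04 × 10⁻⁴ min⁻¹, and the ratio of the two, with time gone from it, is 12.2. So I committed to east, with south-east at 36.2%.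

The forecast also chose east, at 57% and 37%, slightly above mine, holding that “the excess erodes by about 40%”.

**The flask.** East ended at 58.6% and south-east at 36.8%, so east leads. In south-east, left-handed product stood at 35.4% at 40.0 min and 35.9% at 80.0 min, while right-handed product rose from 9.23% to 16.6%. The erosion constant, applied to the computed 58.6%, gives 37.7% for south-east.

    reagent + left-handed substrate → left-handed product (k = 0.00382 M⁻¹ s⁻¹)
    achiral form → waste (k = 8.38 × 10⁻⁵ s⁻¹)
    achiral form → side product (k = 1.05 × 10⁻⁴ s⁻¹)
    right-handed substrate ⇌ achiral form (K = 0.130, k = 8.18 × 10⁻⁵ s⁻¹)
    left-handed product ⇌ right-handed product (k = 1.08 × 10⁻⁴ s⁻¹)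
    reagent ⇌ dormant form (K = 0.967, k = 3.53 × 10⁻⁴ s⁻¹)
    left-handed substrate ⇌ achiral form (K = 0.130, k = 8.18 × 10⁻⁵ s⁻¹)
    reagent + right-handed substrate → right-handed product (k = 1.50 × 10⁻⁴ M⁻¹ s⁻¹)

**Second flask.** For south-east left until 5.0 h, the constant, started from the computed excess of east, gives 3.36%; the computed excess was 5.29%.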